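**Retrosynthetic overview**
1. The target is reached from its 7‑O‑MOM, C4‑dithioketal form by two unmasking steps; rings A and B are bought and dressed first, ring C is formed last.
2. Ring C is closed by a one‑flask [3+3] annulation: C3–C4 by attack of a lithiated ring A dithiane on the CH2 carbon of an (R)‑aryl oxirane, then O1–C8a by displacement of an ortho fluoride by the alkoxide so released.
3. Enabling feature: the acyl carbon C4 and the ether oxygen O1 sit on the adjacent ring A carbons C4a and C8a, and O1–C2–C3 is a 1,2‑O,C unit. Ring C therefore maps onto an oxirane (O1, C2, C3) plus a 2‑fluorobenzaldehyde whose formyl carbon is umpoled as a dithiane; C2 rides in untouched from the oxirane.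
4. The (R)‑oxirane comes from an α‑chloro ketone (asymmetric transfer hydrogenation, closure), made from a methyl benzoate (chloromethyllithium) whose prenyl groups come from a double Suzuki–Miyaura coupling of a dibromide.
5. The ring A partner comes from 2‑fluoro‑4‑hydroxybenzaldehyde (dithioacetalisation, MOM ether).

Key step: step 7

Remark on the chemistry: the single stereocentre (C2) of the target is S as read from the SMILES; both starting materials and prenylboronic acid pinacol ester are assumed to be commercial.

**Step 1**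
Reactants: 1 methyl 3,5-dibromo-4-hydroxybenzoate
Product: 2 methyl 3,5-dibromo-4-methoxybenzoate
Conditions: MeI, K2CO3, DMF, 40 °C
Reagents that add atoms: iodomethane, CI
Why: Williamson O‑methylation of the acidic 2,6‑dibromophenol, with the ester inert to carbonate.

**Step 2**
Reactants: 2 methyl 3,5-dibromo-4-methoxybenzoate
Product: 3 methyl 4-methoxy-3,5-bis(3-methylbut-2-en-1-yl)benzoate
Conditions: prenylboronic acid pinacol ester (2.6 equiv), Pd(OAc)2 (cat.), t‑BuXPhos, K3PO4 (aq), MeCN, 70 °C
Reagents that add atoms: prenylboronic acid pinacol ester, CC(C)=CCB1OC(C)(C)C(C)(C)O1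
Why: Twofold Suzuki–Miyaura coupling of an allylboronate with an aryl bromide, in which the bulky di‑tert‑butylbiarylphosphine should steer reductive elimination to the unsubstituted allyl terminus and so give the linear prenyl groups, while ester and aryl ether are inert.

**Step 3**
Reactants: 3 methyl 4-methoxy-3,5-bis(3-methylbut-2-en-1-yl)benzoate
Product: 4 2-chloro-1-[4-methoxy-3,5-bis(3-methylbut-2-en-1-yl)phenyl]ethan-1-one
Conditions: ICH2Cl, MeLi·LiBr, THF, −78 °C; AcOH quench at −78 °C
Reagents that add atoms: chloroiodomethane, ClCI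
Why: Homologation of an ester with chloromethyllithium made in the flask by iodine–lithium exchange: the lithium hemiketal from one addition is stable at −78 °C, so the ketone is released only on the acidic quench and a second addition is avoided.

**Step 4**
Reactants: 4 2-chloro-1-[4-methoxy-3,5-bis(3-methylbut-2-en-1-yl)phenyl]ethan-1-one
Product: 6 (2R)-2-[4-methoxy-3,5-bis(3-methylbut-2-en-1-yl)phenyl]oxirane, via chlorohydrin 5 (not isolated)
Conditions: RuCl[(S,S)-TsDPEN](p-cymene) (cat.), HCO2H/Et3N (5:2), EtOAc, rt; then NaOH (aq), i‑PrOH, 0 °C to rt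
Reagents that add atoms: none
Why: Noyori–Ikariya asymmetric transfer hydrogenation followed by intramolecular Williamson closure: the (S,S)‑catalyst delivers hydride to the carbonyl face that gives (S)‑1‑phenylethanol from acetophenone, which with CH2Cl in place of CH3 corresponds to the (R)‑chlorohydrin 5, the isolated trisubstituted alkenes are inert to transfer hydrogenation, and hydroxide then closes the oxirane by SN2 at the CH2Cl carbon without touching the stereocentre.

**Step 5**
Reactants: 7 2-fluoro-4-hydroxybenzaldehyde
Product: 8 4-(1,3-dithian-2-yl)-3-fluorophenol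
Conditions: HS(CH2)3SH, BF3·OEt2 (cat.), CH2Cl2, 0 °C to rt
Reagents that add atoms: propane-1,3-dithiol, SCCCS
Why: Lewis‑acid‑catalysed dithioacetalisation of an aromatic aldehyde, with the free phenol and the aryl fluoride inert.

**Step 6**
Reactants: 8 4-(1,3-dithian-2-yl)-3-fluorophenol
Product: 9 2-[2-fluoro-4-(methoxymethoxy)phenyl]-1,3-dithiane
Conditions: MOMCl, i‑Pr2NEt, CH2Cl2, 0 °C to rt
Reagents that add atoms: chloromethyl methyl ether, COCCl
Why: Alkylation of the phenol with an α‑chloro ether (MOM protection), which gives a group that withstands n‑BuLi and alkoxide and is removable with mild acid at the end.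

**Step 7**
Reactants: 9 2-[2-fluoro-4-(methoxymethoxy)phenyl]-1,3-dithiane; 6 (2R)-2-[4-methoxy-3,5-bis(3-methylbut-2-en-1-yl)phenyl]oxirane
Product: 12 (2S)-2-[4-methoxy-3,5-bis(3-methylbut-2-en-1-yl)phenyl]-7-(methoxymethoxy)spiro[chromane-4,2'-[1,3]dithiane], via lithiodithiane 10 (not isolated), via lithium alkoxide 11 (not isolated)
Conditions: 9, n‑BuLi (1.0 equiv), THF, −78 to −30 °C; then 6, −30 °C to rt; then KOt‑Bu (1.0 equiv), DMPU, 60 °C
Reagents that add atoms: none
Why: n‑BuLi removes the dithiane C–H to give the sulfur‑stabilised carbanion 10 (the acyl‑anion equivalent of C4, Corey–Seebach umpolung), 10 opens oxirane 6 by SN2 at its unsubstituted CH2 carbon (the future C3) to give alkoxide 11, and after the switch to a potassium counter‑ion in THF/DMPU this alkoxide oxygen (the future O1) displaces fluoride at the ring A carbon ortho to the dithiane carbon by intramolecular nucleophilic aromatic substitution. The closest known reaction types are the opening of terminal aryl oxiranes by 2‑aryl‑2‑lithio‑1,3‑dithianes and the closure of chromans by attack of a tethered alkoxide on a non‑activated aryl fluoride. Ring C is the only ring closed; it closes as a six‑membered ring by addition–elimination at the C–F carbon (6‑exo attack on the arene), helped by the fully substituted dithiane carbon in the tether. No stereocentre is created: C2 comes from 6 with its C–O bond untouched throughout (the descriptor changes from R to S only because the CIP ranking of its neighbours changes), and because C4 stays a dithioketal there is no enolisable carbonyl and hence no retro‑aldol or retro‑oxa‑Michael path that could racemise it. The step needs opening at CH2 rather than at the benzylic carbon, which the bulk of the tertiary dithianyl anion and the weak donor ability of the out‑of‑plane 4‑methoxy group flanked by two prenyl groups should secure; it also needs lithiation at the dithiane carbon and not at the arene C–H between F and OMOM, which the markedly higher acidity of the dithiane C–H and the low temperature before the oxirane is added should secure.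

**Step 8**
Reactants: 12 (2S)-2-[4-methoxy-3,5-bis(3-methylbut-2-en-1-yl)phenyl]-7-(methoxymethoxy)spiro[chromane-4,2'-[1,3]dithiane]
Product: 13 (2S)-2-[4-methoxy-3,5-bis(3-methylbut-2-en-1-yl)phenyl]-7-(methoxymethoxy)-2,3-dihydro-4H-chromen-4-one
Conditions: MeI (excess), CaCO3, MeCN/H2O (4:1), 45 °C
Reagents that add atoms: water, O
Why: Alkylative hydrolysis of a dithioketal (S‑methylation, ring opening to a thionium ion stabilised by the two oxygen‑substituted positions of ring A, capture by water) under buffered neutral conditions that leave the prenyl alkenes, the MOM ether and the C2 stereocentre untouched, since no base is present to trigger retro‑oxa‑Michael opening.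

**Step 9**
Reactants: 13 (2S)-2-[4-methoxy-3,5-bis(3-methylbut-2-en-1-yl)phenyl]-7-(methoxymethoxy)-2,3-dihydro-4H-chromen-4-one
Product: 14 (2S)-7-hydroxy-2-[4-methoxy-3,5-bis(3-methylbut-2-en-1-yl)phenyl]-2,3-dihydro-4H-chromen-4-one (abyssinone IV 4'-OMe ether)
Conditions: HCl (cat.), MeOH, 40 °C
Reagents that add atoms: none
Why: Acid‑catalysed acetal exchange of the aryl MOM ether with methanol; the flavanone C2–O bond and the prenyl groups (no free phenol ortho to them) should survive brief mild acid, so the (S)‑configuration is retained.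

**Compound list**
1 | methyl 3,5-dibromo-4-hydroxybenzoate | COC(=O)c1cc(Br)c(O)c(Br)c1 | starting material
2 | methyl 3,5-dibromo-4-methoxybenzoate | COC(=O)c1cc(Br)c(OC)c(Br)c1 | intermediate
3 | methyl 4-methoxy-3,5-bis(3-methylbut-2-en-1-yl)benzoate | COC(=O)c1cc(CC=C(C)C)c(OC)c(CC=C(C)C)c1 | intermediate
4 | 2-chloro-1-[4-methoxy-3,5-bis(3-methylbut-2-en-1-yl)phenyl]ethan-1-one | COc1c(CC=C(C)C)cc(C(=O)CCl)cc1CC=C(C)C | intermediate
5 | (1R)-2-chloro-1-[4-methoxy-3,5-bis(3-methylbut-2-en-1-yl)phenyl]ethan-1-ol | COc1c(CC=C(C)C)cc([C@@H](O)CCl)cc1CC=C(C)C | intermediate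
6 | (2R)-2-[4-methoxy-3,5-bis(3-methylbut-2-en-1-yl)phenyl]oxirane | COc1c(CC=C(C)C)cc([C@@H]2CO2)cc1CC=C(C)C | intermediate
7 | 2-fluoro-4-hydroxybenzaldehyde | O=Cc1ccc(O)cc1F | starting material
8 | 4-(1,3-dithian-2-yl)-3-fluorophenol | Oc1ccc(C2SCCCS2)c(F)c1 | intermediate
9 | 2-[2-fluoro-4-(methoxymethoxy)phenyl]-1,3-dithiane | COCOc1ccc(C2SCCCS2)c(F)c1 | intermediate
10 | 2-lithio-2-[2-fluoro-4-(methoxymethoxy)phenyl]-1,3-dithiane | [Li]C1(c2ccc(OCOC)cc2F)SCCCS1 | intermediate
11 | lithium (1S)-2-{2-[2-fluoro-4-(methoxymethoxy)phenyl]-1,3-dithian-2-yl}-1-[4-methoxy-3,5-bis(3-methylbut-2-en-1-yl)phenyl]ethan-1-olate | [Li]O[C@@H](CC1(SCCCS1)c1ccc(OCOC)cc1F)c1cc(CC=C(C)C)c(OC)c(CC=C(C)C)c1 | intermediate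
12 | (2S)-2-[4-methoxy-3,5-bis(3-methylbut-2-en-1-yl)phenyl]-7-(methoxymethoxy)spiro[chromane-4,2'-[1,3]dithiane] | COc1c(CC=C(C)C)cc([C@@H]2CC4(SCCCS4)c3ccc(OCOC)cc3O2)cc1CC=C(C)C | intermediate
13 | (2S)-2-[4-methoxy-3,5-bis(3-methylbut-2-en-1-yl)phenyl]-7-(methoxymethoxy)-2,3-dihydro-4H-chromen-4-one | COc1c(CC=C(C)C)cc([C@@H]2CC(=O)c3ccc(OCOC)cc3O2)cc1CC=C(C)C | intermediate
14 | (2S)-7-hydroxy-2-[4-methoxy-3,5-bis(3-methylbut-2-en-1-yl)phenyl]-2,3-dihydro-4H-chromen-4-one | COc1c(CC=C(C)C)cc([C@@H]2CC(=O)c3ccc(O)cc3O2)cc1CC=C(C)C | target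

**Totals and risks**
Total step count: 9. Longest linear sequence: 7 (steps 1, 2, 3, 4, 7, 8, 9).

Steps most likely to fail:

Step 7. Three processes may spoil it: metalation of the arene C–H between F and OMOM (followed by loss of LiF), attack of the dithianyl anion at the benzylic oxirane carbon, and a slow fluoride displacement during which the hot alkoxide base shifts the prenyl double bonds into conjugation. The fallback sets out from 6 and comes back at 12; it closes the C–O bond by copper catalysis instead of fluoride displacement. Commercial 2‑bromo‑4‑hydroxybenzaldehyde would be converted, as in steps 5 and 6, into 3-bromo-4-(1,3-dithian-2-yl)phenol F1 and then 2-[2-bromo-4-(methoxymethoxy)phenyl]-1,3-dithiane F2. Deprotonation with LDA in THF at −78 °C (no bromine–lithium exchange) would give 2-lithio-2-[2-bromo-4-(methoxymethoxy)phenyl]-1,3-dithiane F3. Addition of 6 would give the lithium alkoxide F4 and, after aqueous quench, the isolated (1S)-2-{2-[2-bromo-4-(methoxymethoxy)phenyl]-1,3-dithian-2-yl}-1-[4-methoxy-3,5-bis(3-methylbut-2-en-1-yl)phenyl]ethan-1-ol F5. F5 would then be cyclised to 12 by Ullmann‑type intramolecular etherification with CuI (cat.), 3,4,7,8‑tetramethyl‑1,10‑phenanthroline and Cs2CO3 in toluene at 100 °C, with no strong base present at elevated temperature.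

Step 2. Regiocontrol at the allyl terminus may be lost (1,1‑dimethylallyl isomers), the second coupling next to the first prenyl group may stall, or the boronate may protodeboronate. The fallback sets out from 2 and comes back at 3; it installs symmetric allyl groups, for which no regiochemical question exists, and turns them into prenyl groups afterwards. A double Suzuki–Miyaura coupling of 2 with allylboronic acid pinacol ester (Pd(OAc)2, SPhos, K3PO4, THF/H2O) would give methyl 4-methoxy-3,5-di(prop-2-en-1-yl)benzoate F6. Olefin cross‑metathesis of F6 with excess 2‑methyl‑2‑butene and second‑generation Grubbs catalyst in CH2Cl2 at 40 °C should give 3.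

Step 8. S‑Methylation at the hindered spiro dithioketal may be slow, and more forcing or oxidative unmasking conditions may then attack the prenyl alkenes or the electron‑rich rings. The fallback sets out from 12 and comes back at 14; it uses sulfur oxidation and acid hydrolysis instead of alkylative hydrolysis. NaIO4 (1.05 equiv, MeOH/H2O, 0 °C) should oxidise one sulfur without touching the alkenes and give (2S)-2-[4-methoxy-3,5-bis(3-methylbut-2-en-1-yl)phenyl]-7-(methoxymethoxy)spiro[chromane-4,2'-[1,3]dithiane] 1'-oxide F7. Treatment of F7 with HCl in aqueous MeOH at 40 °C should release the C4 ketone and cleave the MOM ether in the same operation, giving 14 directly.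

**Further compounds**
F1 | step 7 | 3-bromo-4-(1,3-dithian-2-yl)phenol | Oc1ccc(C2SCCCS2)c(Br)c1
F2 | step 7 | 2-[2-bromo-4-(methoxymethoxy)phenyl]-1,3-dithiane | COCOc1ccc(C2SCCCS2)c(Br)c1
F3 | step 7 | 2-lithio-2-[2-bromo-4-(methoxymethoxy)phenyl]-1,3-dithiane | [Li]C1(c2ccc(OCOC)cc2Br)SCCCS1
F4 | step 7 | lithium (1S)-2-{2-[2-bromo-4-(methoxymethoxy)phenyl]-1,3-dithian-2-yl}-1-[4-methoxy-3,5-bis(3-methylbut-2-en-1-yl)phenyl]ethan-1-olate | [Li]O[C@@H](CC1(SCCCS1)c1ccc(OCOC)cc1Br)c1cc(CC=C(C)C)c(OC)c(CC=C(C)C)c1
F5 | step 7 | (1S)-2-{2-[2-bromo-4-(methoxymethoxy)phenyl]-1,3-dithian-2-yl}-1-[4-methoxy-3,5-bis(3-methylbut-2-en-1-yl)phenyl]ethan-1-ol | O[C@@H](CC1(SCCCS1)c1ccc(OCOC)cc1Br)c1cc(CC=C(C)C)c(OC)c(CC=C(C)C)c1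
F6 | step 2 | methyl 4-methoxy-3,5-di(prop-2-en-1-yl)benzoate | COC(=O)c1cc(CC=C)c(OC)c(CC=C)c1
F7 | step 8 | (2S)-2-[4-methoxy-3,5-bis(3-methylbut-2-en-1-yl)phenyl]-7-(methoxymethoxy)spiro[chromane-4,2'-[1,3]dithiane] 1'-oxide (mixture of diastereomers at sulfur and C4) | COc1c(CC=C(C)C)cc([C@@H]2CC4(SCCCS4=O)c3ccc(OCOC)cc3O2)cc1CC=C(C)C
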